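**Retrosynthetic overview**
- Eugenyl acetate 1 is the precursor of carbinol 2: C–O disconnection at the stereocentre, by enantioselective Markovnikov hydration (the new step).
- Carbinol 2 and 4-allyl-2,6-dimethoxyphenol 3 are the two halves of ether 4: the key C(sp3)–OAr disconnection, by Mitsunobu coupling with inversion.
- Ether 4 is the acetate of target 5: phenol unmasking.
- No ring is formed; both benzene rings are bought intact.

Assumption: the sense of induction of the proposed cobalt catalyst cannot be predicted with certainty, so the ligand enantiomer that gives (R)-2 is used. Catalyst Co-1 (new design) is the Co(II) complex of the salen from enantiopure 1,2-diphenylethane-1,2-diamine and 5-tert-butyl-3-(2-naphthyl)salicylaldehyde.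

The target's single stereocentre is (S). It is set as (R) in step 1 and inverted to (S) in step 2.

**Step 1**
Reactants: 1 4-allyl-2-methoxyphenyl acetate (eugenyl acetate)
Product: 2 4-[(2R)-2-hydroxypropyl]-2-methoxyphenyl acetate
Conditions: Co-1 (5 mol%), N-fluoro-2,4,6-trimethylpyridinium triflate (1.3 equiv), PhSiH3 (1.2 equiv), H2O (20 equiv), acetone, 0 °C
Reagents that add atoms: water, O
Why: Proposed new method: enantioselective Markovnikov hydration of an unactivated allylarene by chiral Co–salen hydrogen-atom-transfer/radical–polar crossover catalysis. Co(III)–H (from Co(II), the N–F oxidant and silane) delivers H• to the terminal CH2 to give the secondary radical, which is captured reversibly as two diastereomeric sec-alkyl–Co(III) species. Oxidation to alkyl–Co(IV) and invertive SN2-type displacement by water is faster for the diastereomer whose arene stacks against the naphthyl wall of the ligand (CH3 versus CH2Ar differentiation), so the chosen ligand enantiomer delivers (R)-2 under Curtin–Hammett control. The closest known reaction types are the racemic intermolecular Co(salen)/N-fluoropyridinium/silane hydroalkoxylation of unactivated alkenes, its enantioselective intramolecular variants, and the racemic Mukaiyama hydration.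

**Step 2**
Reactants: 2 4-[(2R)-2-hydroxypropyl]-2-methoxyphenyl acetate; 3 4-allyl-2,6-dimethoxyphenol (methoxyeugenol)
Product: 4 4-[(2S)-2-(4-allyl-2,6-dimethoxyphenoxy)propyl]-2-methoxyphenyl acetate
Conditions: PPh3 (1.5 equiv), DIAD (1.5 equiv), 3 (1.3 equiv), THF, 0 °C → rt
Reagents that add atoms: none
Why: Mitsunobu reaction; the phenol O–H of 3 displaces the activated carbinol oxygen of 2 by SN2 with clean inversion ((R)-carbinol → (S)-aryl ether), and the aryl acetate and both allyl groups are inert under these neutral conditions.

**Step 3**
Reactants: 4 4-[(2S)-2-(4-allyl-2,6-dimethoxyphenoxy)propyl]-2-methoxyphenyl acetate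
Product: 5 4-[(2S)-2-(4-allyl-2,6-dimethoxyphenoxy)propyl]-2-methoxyphenol (target)
Conditions: K2CO3 (0.2 equiv), MeOH, 0 °C → rt
Reagents that add atoms: none
Why: Base-catalysed transesterification (methanolysis) of the aryl acetate; the alkyl aryl ether, the stereocentre and the allyl groups do not react with catalytic carbonate in methanol at room temperature.

**Compound list**
1 | 4-allyl-2-methoxyphenyl acetate (eugenyl acetate) | C=CCc1ccc(OC(C)=O)c(OC)c1 | starting material
2 | 4-[(2R)-2-hydroxypropyl]-2-methoxyphenyl acetate | CC(=O)Oc1ccc(C[C@@H](C)O)cc1OC | intermediate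
3 | 4-allyl-2,6-dimethoxyphenol (methoxyeugenol) | C=CCc1cc(OC)c(O)c(OC)c1 | starting material
4 | 4-[(2S)-2-(4-allyl-2,6-dimethoxyphenoxy)propyl]-2-methoxyphenyl acetate | C=CCc1cc(OC)c(O[C@@H](C)Cc2ccc(OC(C)=O)c(OC)c2)c(OC)c1 | intermediate
5 | 4-[(2S)-2-(4-allyl-2,6-dimethoxyphenoxy)propyl]-2-methoxyphenol | C=CCc1cc(OC)c(O[C@@H](C)Cc2ccc(O)c(OC)c2)c(OC)c1 | target

**Total step count:** 3
**Longest linear sequence:** 3 steps (1 → 2 → 4 → 5); phenol 3 is purchased.

**Steps most likely to fail**

Step 1 (proposed new method). The risks are modest enantioselectivity, Co–H isomerisation of the allyl group to the propenyl arene, competing hydrofluorination, and aryl participation eroding the ee. The fallback uses known chemistry, sets out from 1 and comes back at 2. Tsuji–Wacker oxidation of 1 (PdCl2 cat., CuCl, O2, DMF/H2O, rt) gives the methyl ketone 2-methoxy-4-(2-oxopropyl)phenyl acetate F1. This is reduced with a purified (R)-selective (anti-Prelog) NADPH-dependent alcohol dehydrogenase (Lactobacillus kefir type, i-PrOH as hydride source, pH 7 buffer, 30 °C) to 2.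

Step 2. The risks are E2 elimination of the homobenzylic oxyphosphonium to the propenyl arene and sluggish reaction of the hindered, weakly acidic phenol. The fallback replaces the redox condensation by a Williamson-type SN2 on a pre-formed sulfonate; it sets out from 2 (with 3) and comes back at 4. Alcohol 2 is converted (Tf2O, 2,6-lutidine, CH2Cl2, −78 °C) into (2R)-1-(4-acetoxy-3-methoxyphenyl)propan-2-yl trifluoromethanesulfonate F2. Phenol 3 is converted (KHMDS, THF) into potassium 4-allyl-2,6-dimethoxyphenolate F3. Adding F3 (1.05 equiv, 18-crown-6) to F2 at −78 → −30 °C gives 4 by displacement with inversion. The low temperature is chosen so that substitution outruns acetyl transfer from the aryl acetate to the phenolate.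

Step 3. The risk is low: base-induced migration of an allyl double bond into conjugation or air oxidation of the phenolate. The fallback is enzymatic and neutral; it sets out from 4 and comes back at 5. Immobilised Candida antarctica lipase B with n-butanol in MTBE at 40 °C transfers the acetyl group to butanol; no new compound lies on the way.

**Further compounds**
F1 | step 1 | 2-methoxy-4-(2-oxopropyl)phenyl acetate | CC(=O)Cc1ccc(OC(C)=O)c(OC)c1
F2 | step 2 | (2R)-1-(4-acetoxy-3-methoxyphenyl)propan-2-yl trifluoromethanesulfonate | CC(=O)Oc1ccc(C[C@@H](C)OS(=O)(=O)C(F)(F)F)cc1OC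
F3 | step 2 | potassium 4-allyl-2,6-dimethoxyphenolate | C=CCc1cc(OC)c([O-])c(OC)c1.[K+]
F0 | step 3 | none | none
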